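**Retrosynthetic overview**
1. Target 7 ⇐ hydrogenolysis of its 3,7,4'-tri-O-benzyl ether 6; 6 ⇐ MeMgBr addition to methyl ketone 5.
2. Key disconnection, C6–C1'' on the intact flavonol: 5 ⇐ 6-iodide 3 + the butanone homoenolate (β-palladated ketone) released from 1-methylcyclopropanol 4.
3. 3 ⇐ 5-OH-directed C6 iodination of 2; 2 ⇐ selective tri-O-benzylation of kaempferol 1.
4. Rings: none is built; rings A, C and B come intact from kaempferol, and only the C6 side chain is constructed.

Assumption: the target has no stereocentre, so no stereocontrol is needed; kaempferol (a bulk botanical flavonol) and 1-methylcyclopropanol are taken as commercial.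

**Step 1**
Reactants: 1 kaempferol
Product: 2 3,7-bis(benzyloxy)-2-[4-(benzyloxy)phenyl]-5-hydroxy-4H-chromen-4-one
Conditions: BnBr (3.3 equiv), K2CO3 (3.5 equiv), DMF, rt → 40 °C
Reagents that add atoms: benzyl bromide, BrCc1ccccc1
Why: Williamson ether synthesis under mild carbonate conditions alkylates the three acidic hydroxyls (C3, C7, C4'), while the 5-OH, held in a hydrogen bond to the C4 carbonyl, stays free.

**Step 2**
Reactants: 2 3,7-bis(benzyloxy)-2-[4-(benzyloxy)phenyl]-5-hydroxy-4H-chromen-4-one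
Product: 3 3,7-bis(benzyloxy)-2-[4-(benzyloxy)phenyl]-5-hydroxy-6-iodo-4H-chromen-4-one
Conditions: benzyltrimethylammonium dichloroiodate (1.1 equiv), CaCO3 (1.5 equiv), CH2Cl2/MeOH (5:2), rt, dark
Reagents that add atoms: benzyltrimethylammonium dichloroiodate, C[N+](C)(C)Cc1ccccc1.Cl[I-]Cl
Why: Electrophilic aromatic iodination of ring A, where the free chelated 5-OH steers the iodonium equivalent to its ortho position C6 rather than C8; ring B is deactivated by conjugation to the pyranone and the 3-OH is masked against oxidation.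

**Step 3**
Reactants: 3 3,7-bis(benzyloxy)-2-[4-(benzyloxy)phenyl]-5-hydroxy-6-iodo-4H-chromen-4-one; 4 1-methylcyclopropanol (2 equiv)
Product: 5 3,7-bis(benzyloxy)-2-[4-(benzyloxy)phenyl]-5-hydroxy-6-(3-oxobutyl)-4H-chromen-4-one
Conditions: Pd(OAc)2 (10 mol %), XPhos (2-dicyclohexylphosphino-2',4',6'-triisopropylbiphenyl, 20 mol %), Cs2CO3 (3 equiv), toluene/1,4-dioxane (4:1), 80 °C, argon
Reagents that add atoms: none
Why: Palladium-catalysed ring-opening cross-coupling of a cyclopropanol, in which zerovalent palladium inserts into the C6–I bond, the cyclopropoxide binds the divalent arylpalladium, strain-driven β-carbon elimination unmasks the ketone homoenolate (nucleophilic at the carbon that is electrophilic in methyl vinyl ketone) and reductive elimination joins it to the former aryl-iodide carbon; the bulky biarylphosphine suppresses β-hydride elimination and the free 5-OH is carried as its cesium phenoxide.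

**Step 4**
Reactants: 5 3,7-bis(benzyloxy)-2-[4-(benzyloxy)phenyl]-5-hydroxy-6-(3-oxobutyl)-4H-chromen-4-one
Product: 6 3,7-bis(benzyloxy)-2-[4-(benzyloxy)phenyl]-5-hydroxy-6-(3-hydroxy-3-methylbutyl)-4H-chromen-4-one
Conditions: MeMgBr (3.5 equiv), THF, −78 → 0 °C; then H2O/pH 7 phosphate buffer
Reagents that add atoms: methylmagnesium bromide, C[Mg]Br
Why: Grignard 1,2-addition, in which the first equivalent turns the 5-OH into a magnesium phenoxide chelated to C4=O and so further deactivates the vinylogous-ester pyranone carbonyl, leaving the aliphatic methyl ketone to react selectively at low temperature; the neutral quench avoids acid-catalysed cyclisation of the new tertiary alcohol onto O5 or O7, and the carbinol carbon (two methyls) is not a stereocentre.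

**Step 5**
Reactants: 6 3,7-bis(benzyloxy)-2-[4-(benzyloxy)phenyl]-5-hydroxy-6-(3-hydroxy-3-methylbutyl)-4H-chromen-4-one
Product: 7 3,5,7-trihydroxy-6-(3-hydroxy-3-methylbutyl)-2-(4-hydroxyphenyl)-4H-chromen-4-one (target)
Conditions: H2 (1 atm), 10% Pd/C, EtOAc/MeOH (1:1), rt
Reagents that add atoms: none
Why: Catalytic hydrogenolysis of the three benzyl ethers under neutral conditions leaves the tetrasubstituted C2=C3 bond, the pyranone and the non-benzylic tertiary alcohol intact and avoids the acid that would close a dimethylchroman ring.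

**Compound list**
1 | kaempferol (3,5,7-trihydroxy-2-(4-hydroxyphenyl)-4H-chromen-4-one) | O=c1c(O)c(-c2ccc(O)cc2)oc2cc(O)cc(O)c12 | starting material
2 | 3,7-bis(benzyloxy)-2-[4-(benzyloxy)phenyl]-5-hydroxy-4H-chromen-4-one | O=c1c(OCc2ccccc2)c(-c2ccc(OCc3ccccc3)cc2)oc2cc(OCc3ccccc3)cc(O)c12 | intermediate
3 | 3,7-bis(benzyloxy)-2-[4-(benzyloxy)phenyl]-5-hydroxy-6-iodo-4H-chromen-4-one | O=c1c(OCc2ccccc2)c(-c2ccc(OCc3ccccc3)cc2)oc2cc(OCc3ccccc3)c(I)c(O)c12 | intermediate
4 | 1-methylcyclopropanol | CC1(O)CC1 | starting material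
5 | 3,7-bis(benzyloxy)-2-[4-(benzyloxy)phenyl]-5-hydroxy-6-(3-oxobutyl)-4H-chromen-4-one | CC(=O)CCc1c(OCc2ccccc2)cc2oc(-c3ccc(OCc4ccccc4)cc3)c(OCc3ccccc3)c(=O)c2c1O | intermediate
6 | 3,7-bis(benzyloxy)-2-[4-(benzyloxy)phenyl]-5-hydroxy-6-(3-hydroxy-3-methylbutyl)-4H-chromen-4-one | CC(C)(O)CCc1c(OCc2ccccc2)cc2oc(-c3ccc(OCc4ccccc4)cc3)c(OCc3ccccc3)c(=O)c2c1O | intermediate
7 | 3,5,7-trihydroxy-6-(3-hydroxy-3-methylbutyl)-2-(4-hydroxyphenyl)-4H-chromen-4-one | CC(C)(O)CCc1c(O)cc2oc(-c3ccc(O)cc3)c(O)c(=O)c2c1O | target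

**Step count:** 5 steps in total; longest linear sequence 5 steps (1 → 2 → 3 → 5 → 6 → 7).

**Steps most likely to fail**

Step 3 (key coupling). The aryl iodide is electron-rich, flanked by two oxygens and carries an ortho phenoxide, so oxidative addition and reductive elimination may be slow and protodeiodination or β-hydride elimination may win. Fallback, setting out from 3 and coming back at 6: Negishi coupling of 3 with the preformed ester homoenolate (3-ethoxy-3-oxopropyl)zinc bromide (3 equiv, one consumed by the 5-OH; Pd(OAc)2/SPhos, THF, 50 °C) gives ethyl 3-{3,7-bis(benzyloxy)-2-[4-(benzyloxy)phenyl]-5-hydroxy-4-oxo-4H-chromen-6-yl}propanoate F1. Double addition of MeMgBr (5 equiv, THF, −40 → 0 °C) to this ester gives 6 directly, bypassing 5.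

Step 4 (Grignard addition). MeMgBr may attack the pyranone (C4 or C2) or enolise the ketone. Fallback, setting out from 5 and coming back at 6: Wittig methylenation (methyltriphenylphosphonium bromide/KOtBu, 3 equiv, THF, 0 °C → rt; the ylide ignores the vinylogous-ester C4 carbonyl) gives 3,7-bis(benzyloxy)-2-[4-(benzyloxy)phenyl]-5-hydroxy-6-(3-methylbut-3-en-1-yl)-4H-chromen-4-one F2. Mukaiyama hydration (Co(acac)2 cat., PhSiH3, O2, iPrOH/THF, rt) then installs the Markovnikov tertiary alcohol of 6 by a radical, acid-free path.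

Step 1 (selective protection). Di-, tri- and tetra-benzylated mixtures or C-benzylation may lower the yield of 2. Fallback, setting out from 1 and coming back at 2: exhaustive benzylation (BnBr 6 equiv, K2CO3, DMF, 80 °C) gives 3,5,7-tris(benzyloxy)-2-[4-(benzyloxy)phenyl]-4H-chromen-4-one F3. Chelation-controlled cleavage of only the 5-O-benzyl ether (BCl3 1.05 equiv, CH2Cl2, −78 °C; boron bridges C4=O and O5) then returns 2.

**Further compounds**
F1 | step 3 | ethyl 3-{3,7-bis(benzyloxy)-2-[4-(benzyloxy)phenyl]-5-hydroxy-4-oxo-4H-chromen-6-yl}propanoate | CCOC(=O)CCc1c(OCc2ccccc2)cc2oc(-c3ccc(OCc4ccccc4)cc3)c(OCc3ccccc3)c(=O)c2c1O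
F2 | step 4 | 3,7-bis(benzyloxy)-2-[4-(benzyloxy)phenyl]-5-hydroxy-6-(3-methylbut-3-en-1-yl)-4H-chromen-4-one | C=C(C)CCc1c(OCc2ccccc2)cc2oc(-c3ccc(OCc4ccccc4)cc3)c(OCc3ccccc3)c(=O)c2c1O
F3 | step 1 | 3,5,7-tris(benzyloxy)-2-[4-(benzyloxy)phenyl]-4H-chromen-4-one | O=c1c(OCc2ccccc2)c(-c2ccc(OCc3ccccc3)cc2)oc2cc(OCc3ccccc3)cc(OCc3ccccc3)c12
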